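**Remark (assumption).** The target SMILES assigns no configuration to the hindered C3–C1' axis, so 13 is treated as having no stereogenic element to control.

## Structural features

Talarominine A (13) is a benzofuran in which benzene ring A is fused to furan ring B. C2 carries a CH2CH2CO2Me chain, C3 a benzene ring C, C4 a methyl group and C6 a free hydroxyl. Ring C is bonded through C1' and is a 2,4-dimethylresorcinol: hydroxyls at C3' and C5', methyls at C4' (between the oxygens) and C6' (next to C1'), hydrogen only at C2'. There is no stereocentre. The C3–C1' bond is flanked by the C2 chain, the peri methyl at C4 and the C6' methyl, so rotation is hindered. The fragile groups are the methyl ester (lost to hydroxide, BBr3 or strong nucleophiles), the three electron-rich phenols and the benzofuran, which are easily halogenated or oxidised. The real difficulty is the C3–C1' bond: it is a triply ortho-substituted biaryl bond, and C1' lies meta to both ring C oxygens, where the directing effects of a resorcinol give no help. The key step uses the fact that ring C, at a lower oxidation level, is a 2,4-dimethylcyclohexane-1,3-dione with C3' and C5' as carbonyls, C4' between them, and C1' as the β carbon of an enone on benzofuran C3.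

## Logic of the disconnections

**13 to 12.** No skeletal bond is cut. Ring C is taken back to the cyclohexane-1,3-dione level by adding one molecule of hydrogen (C3' and C5' become ketones; C1', C2', C4' and C6' become sp3). The reason is that a dione can be assembled by carbonyl condensation with C1' automatically meta to both oxygens, and the crowded biaryl bond becomes an ordinary sp3–sp2 bond. The demand on the forward step is a dehydrogenation that leaves a methyl ester, free phenols and the benzofuran alone, which points to a neutral, heterogeneous palladium catalyst as the last step.

**12 to 10.** A methoxycarbonyl group is put back on C6' (C6'–CO2Me bond). This makes C6' the carbon of a malonate and so a nucleophile that methoxide can generate. The demand is that its later removal must distinguish a quaternary β-keto ester from the side-chain ester; a dealkylative decarboxylation does this, whereas hydroxide would cleave both.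

**10 to 7 and 8.** The bonds C1'–C6' and C4'–C5' are cut. This takes ring C apart into an enone that already holds C1' to C4' with the C4' methyl, and the malonate 8 that holds C5', C6' and the C6' methyl. One ring and the hindered bond to C3 are removed in a single operation. The forward step needs conjugate addition and then ring closure through the ethyl-side carbon only. The ring A oxygen of 7 is left as a free hydroxyl instead of an ether: a phenoxide is a cross-conjugated spectator in the annulation, and no late ether cleavage is then needed that would also destroy the ester.

**7 to 5 and 6.** The bonds O1–C2 and C3–C(vinyl) are cut. Ring B and the whole enone arm are traced back to an ortho-alkynyl phenol and the vinyl ketone 6. The gain is that the furan ring and the C3 substituent arise together, without a C3 halide or aldehyde as intermediate. The demand is a free ortho hydroxyl. An alkyl-substituted alkyne that also carries an ester is not expected to cyclise cleanly through a methyl ether oxygen under electrophilic activation, because the ester carbonyl competes as nucleophile and addition across the triple bond takes over.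

**5 to 3 and 4.** The aryl–alkyne bond (future C3a–C3) is cut. This gives an aryl iodide and the terminal alkyne 4, which already contains the C2 chain with its ester. The demand is a coupling mild enough that the alkynyl phenol does not cyclise prematurely.

**3 to 2 to 1.** The two O–H bonds of 3 are traced to O–CH3 bonds and the C–I bond to C–H. Iodination is placed on 1 because its two oxygens are equivalent, so only one iodide flanked by oxygen and methyl can form; an arene with two different oxygens would have two competing ortho positions. The demand is that the ether cleavage with BBr3 is done at this early stage, before any ester is present.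

## Other disconnections considered

**Alternative 1:** The cut removes O1–C2 and C2–C3. C2 and its three-carbon chain come from the sulfonium salt A3; the rest comes from the tosylmethyl phenol A2, in which the future C3 already carries ring C.
- Forward step: Cs2CO3 eliminates sulfinate from A2 to an ortho-quinone methide and deprotonates A3. The sulfur-bearing carbon of the ylide adds to the exocyclic carbon and the phenoxide displaces dimethyl sulfide, which should give the trans-dihydrobenzofuran A1. A shift of the side-chain double bond into the ring would give the benzofuran A4; cleavage of three methyl ethers and re-esterification would complete 13.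
- In its favour: the conditions are mild, two aromatic pieces are joined convergently, and no high-temperature dehydrogenation is needed, which is a point on which it is better than the chosen plan. Like the chosen plan it makes the hindered C3–C1' bond at an sp3 carbon and lets its stereocentres vanish on aromatisation; on this the two are equal.
- Against it here: the quinone methide from A2 must become planar although its exocyclic carbon bears a doubly ortho-substituted aryl group and sits next to the C4 methyl. The allylic ylide is ambident and can react through its γ carbon. The isomerisation must move a double bond out of conjugation with the ester. Ring C must be supplied with a handle at C1', meta to both oxygens, against the directing effects of its own methoxy groups.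
- Comparison: the three aryl methyl ethers need BBr3, which also attacks the ester, so the end game is longer. The count would be nine steps or more against seven.

**Alternative 2:** The cut is C3–C3a. The precursor is the α-aryloxy ketone A5, from a brominated ring A phenol and an α-bromo ketone of ring C.
- Forward step: polyphosphoric acid or Bi(OTf)3 activates the aryl ketone, the ring A carbon ortho to the ether oxygen attacks, water is lost and the furan ring of A6 closes. The bromine that blocks the second ortho position is then removed to give A4, and 13 follows by demethylation and re-esterification.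
- In its favour: this is classical acid chemistry with no precious metal in the key step. Ring C is aromatic throughout, so no dehydrogenation is needed (better than the chosen plan). The regiochemistry of ring A is fixed without doubt by the blocking group (equal to the symmetric iodination of the chosen plan).
- Against it here: closure must take place at a ring A carbon flanked by the methyl group, onto a ketone twisted out of conjugation by the C6' methyl. The crowded, fully substituted C3 is thus made in a Friedel–Crafts-type step, where acid-promoted 1,2-aryl migration to a 2-aryl benzofuran is a recognised escape. The methyl ester must survive hot acid. Blocking and unblocking cost two steps. The ring C ketone again needs a handle at C1', and three methyl ethers must be cleaved at the end.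
- Comparison: the chosen plan forms the same bond environment under reversible, base-mediated conditions instead of strong acid. About ten steps would be needed, clearly more than seven.

**Alternative 3:** The cut is C5–C6 of ring A. The benzene ring is grown on a tetrasubstituted furan, the furylacetic acid A7.
- Forward step: Ac2O and NaOAc convert the acid through a mixed anhydride into a ketene, which closes a 6π system with the furan double bond and the isopropenyl group. Enolisation and acetylation give A8.
- In its favour: the substitution pattern of ring A is set without any regiochemical question, which is better than any arene substitution. The ring A oxygen arrives as an acetate that methanolysis removes without touching the ester (equal to the chosen plan, where that oxygen is never protected after step 2). A thermal pericyclic closure is little affected by crowding, so it is equal to or better than a hindered Michael addition.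
- Against it here: all complexity is moved into A7, a furan with four different substituents that includes the crowded aryl–furan bond. That bond would need a cross-coupling of two doubly ortho-substituted partners or a long furan synthesis, and it is exactly the bond the chosen plan avoids making between sp2 carbons. Ring C still enters with a C1' handle and two methyl ethers, so BBr3 and re-esterification remain. The ketene can be intercepted by acetate or can dimerise.
- Comparison: this is the longest of the four plans, well over ten steps.

Key step: step 5

## Route

Step 1
Reactants: 1 3,5-dimethoxytoluene (1,3-dimethoxy-5-methylbenzene)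
Product: 2 2-iodo-1,5-dimethoxy-3-methylbenzene
Conditions: NIS, TFA (cat.), MeCN, rt
Reagents that add atoms: N-iodosuccinimide, O=C1CCC(=O)N1I
Why: Electrophilic aromatic iodination; the position between a methoxy group and the methyl group is ortho to one oxygen, para to the other and less crowded than the position between the two methoxy groups, and the two such positions of 1 are equivalent, so a single monoiodide is expected.

Step 2
Reactants: 2 2-iodo-1,5-dimethoxy-3-methylbenzene
Product: 3 4-iodo-5-methylbenzene-1,3-diol
Conditions: BBr3, CH2Cl2, −78 °C to rt; then H2O, 0 °C
Reagents that add atoms: none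
Why: Lewis acid ether cleavage: BBr3 binds each ether oxygen and bromide removes the methyl group by SN2; the aryl iodide is inert and no ester is present yet, so the harsh reagent is used where it can do no damage.

Step 3
Reactants: 3 4-iodo-5-methylbenzene-1,3-diol; 4 methyl pent-4-ynoate
Product: 5 methyl 5-(2,4-dihydroxy-6-methylphenyl)pent-4-ynoate
Conditions: Pd(PPh3)2Cl2 (3 mol%), CuI (5 mol%), Et3N, THF, rt, Ar
Reagents that add atoms: none
Why: Sonogashira coupling of an aryl iodide, which should react at room temperature so that the 2-alkynylphenol is not cycloisomerised by the copper salt; free phenols are tolerated under amine base and the ester is untouched.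

Step 4
Reactants: 5 methyl 5-(2,4-dihydroxy-6-methylphenyl)pent-4-ynoate; 6 pent-1-en-3-one (ethyl vinyl ketone)
Product: 7 methyl 3-{6-hydroxy-4-methyl-3-[(E)-3-oxopent-1-en-1-yl]-1-benzofuran-2-yl}propanoate
Conditions: PdCl2 (5 mol%), KI (0.5 equiv), 6 (5 equiv), DMF, air, 80 °C
Reagents that add atoms: none
Why: Divalent palladium activates the alkyne for anti attack of the ortho hydroxyl (5-endo-dig oxypalladation), the benzofuran-3-yl palladium species inserts the vinyl ketone, and β-hydride elimination gives the E enone while air returns zerovalent palladium to the divalent state (Wacker-type cyclisation followed by oxidative Heck coupling, a known reaction of 2-alkynylphenols with electron-poor alkenes). The hydroxyl para to the alkyne cannot reach it and stays free as the C6 hydroxyl of the target.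

Step 5
Reactants: 7 methyl 3-{6-hydroxy-4-methyl-3-[(E)-3-oxopent-1-en-1-yl]-1-benzofuran-2-yl}propanoate; 8 dimethyl methylmalonate (dimethyl 2-methylpropanedioate)
Product: 10 methyl 2-[6-hydroxy-2-(3-methoxy-3-oxopropyl)-4-methyl-1-benzofuran-3-yl]-1,5-dimethyl-4,6-dioxocyclohexane-1-carboxylate (racemic mixture of diastereomers), via Michael adduct 9 (not isolated)
Conditions: NaOMe (3.5 equiv), 8 (1.5 equiv), MeOH, reflux, N2; then aq. HCl
Reagents that add atoms: none
Why: Methoxide deprotonates the phenol (a spectator, cross-conjugated with the enone) and the malonate 8, whose soft, stabilised anion adds to the β carbon of 7 to give 9 (bond C1'–C6'). Proton exchange then gives the ketone enolate on the ethyl side, whose carbon attacks one of the two malonate ester groups and expels methoxide (bond C4'–C5'); this 6-(enolendo)-exo-trig Claisen closure forms the only new ring. The closest known reaction type is the Michael–Claisen annulation of enones with malonates that gives 5-substituted cyclohexane-1,3-diones. Every step is reversible, but the product is deprotonated at once to its stabilised 1,3-dione enolate, which drains the equilibria and should compensate for the hindered approach to the β carbon next to the disubstituted benzofuran. Conjugate addition is secured by the stabilised nucleophile, since carbonyl addition is reversible and unproductive; the Claisen step can use only the ethyl carbon, because the other α carbon would close a four-membered ring and attack on the side-chain ester would need a nine-membered ring. Methyl esters with methoxide make transesterification degenerate. The three new stereocentres (C1, C2 and C5 of the cyclohexane) are not controlled; C5 equilibrates through the enolate, and a mixture is acceptable because all three become sp2 carbons in step 7.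

Step 6
Reactants: 10 methyl 2-[6-hydroxy-2-(3-methoxy-3-oxopropyl)-4-methyl-1-benzofuran-3-yl]-1,5-dimethyl-4,6-dioxocyclohexane-1-carboxylate
Product: 12 methyl 3-[3-(2,4-dimethyl-3,5-dioxocyclohexyl)-6-hydroxy-4-methyl-1-benzofuran-2-yl]propanoate (racemic mixture of diastereomers), via β-keto acid 11 (not isolated)
Conditions: LiCl, H2O, DMSO, 150 °C
Reagents that add atoms: none
Why: Krapcho dealkoxycarbonylation: chloride attacks the O-methyl group of the activated quaternary β-keto ester, whose carbonyl hydroxide would reach poorly, and the carboxylate 11 loses CO2 through the neighbouring ketone. An isolated methyl propanoate on a quaternary β-keto ester substrate is known to survive these conditions, so the side-chain ester of the target is kept; the new C–H stereocentre is uncontrolled and is erased in step 7.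

Step 7
Reactants: 12 methyl 3-[3-(2,4-dimethyl-3,5-dioxocyclohexyl)-6-hydroxy-4-methyl-1-benzofuran-2-yl]propanoate
Product: 13 talarominine A, methyl 3-[3-(3,5-dihydroxy-2,4-dimethylphenyl)-6-hydroxy-4-methyl-1-benzofuran-2-yl]propanoate
Conditions: Pd/C (10 wt% Pd), diglyme, reflux, N2 sweep
Reagents that add atoms: none
Why: Heterogeneous acceptorless dehydrogenation of a cyclohexane-1,3-dione to a resorcinol over palladium, driven by aromatisation and by removal of H2 in the gas stream. The neutral conditions spare the ester, the phenols and the fully substituted furan double bond, and the three stereocentres of 12 disappear.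

## Compound list

1 | 3,5-dimethoxytoluene (1,3-dimethoxy-5-methylbenzene) | COc1cc(C)cc(OC)c1 | starting material
2 | 2-iodo-1,5-dimethoxy-3-methylbenzene | COc1cc(C)c(I)c(OC)c1 | intermediate
3 | 4-iodo-5-methylbenzene-1,3-diol | Cc1cc(O)cc(O)c1I | intermediate
4 | methyl pent-4-ynoate | C#CCCC(=O)OC | starting material
5 | methyl 5-(2,4-dihydroxy-6-methylphenyl)pent-4-ynoate | COC(=O)CCC#Cc1c(C)cc(O)cc1O | intermediate
6 | pent-1-en-3-one | C=CC(=O)CC | starting material
7 | methyl 3-{6-hydroxy-4-methyl-3-[(E)-3-oxopent-1-en-1-yl]-1-benzofuran-2-yl}propanoate | COC(=O)CCc1oc2cc(O)cc(C)c2c1/C=C/C(=O)CC | intermediate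
8 | dimethyl methylmalonate (dimethyl 2-methylpropanedioate) | COC(=O)C(C)C(=O)OC | starting material
9 | dimethyl 2-{1-[6-hydroxy-2-(3-methoxy-3-oxopropyl)-4-methyl-1-benzofuran-3-yl]-3-oxopentyl}-2-methylpropanedioate (racemic) | COC(=O)CCc1oc2cc(O)cc(C)c2c1C(CC(=O)CC)C(C)(C(=O)OC)C(=O)OC | intermediate
10 | methyl 2-[6-hydroxy-2-(3-methoxy-3-oxopropyl)-4-methyl-1-benzofuran-3-yl]-1,5-dimethyl-4,6-dioxocyclohexane-1-carboxylate (racemic mixture of diastereomers) | COC(=O)CCc1oc2cc(O)cc(C)c2c1C1CC(=O)C(C)C(=O)C1(C)C(=O)OC | intermediate
11 | 2-[6-hydroxy-2-(3-methoxy-3-oxopropyl)-4-methyl-1-benzofuran-3-yl]-1,5-dimethyl-4,6-dioxocyclohexane-1-carboxylic acid (racemic mixture of diastereomers) | COC(=O)CCc1oc2cc(O)cc(C)c2c1C1CC(=O)C(C)C(=O)C1(C)C(=O)O | intermediate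
12 | methyl 3-[3-(2,4-dimethyl-3,5-dioxocyclohexyl)-6-hydroxy-4-methyl-1-benzofuran-2-yl]propanoate (racemic mixture of diastereomers) | COC(=O)CCc1oc2cc(O)cc(C)c2c1C1CC(=O)C(C)C(=O)C1C | intermediate
13 | talarominine A, methyl 3-[3-(3,5-dihydroxy-2,4-dimethylphenyl)-6-hydroxy-4-methyl-1-benzofuran-2-yl]propanoate | COC(=O)CCc1oc2cc(O)cc(C)c2c1-c1cc(O)c(C)c(O)c1C | target

## Step count and least certain steps

Total: 7 steps. Longest linear sequence: 7 steps (1 to 13); the route is linear, with 4, 6 and 8 purchased.

**Step 4 (oxidative cyclisation and alkenylation).**
- What may go wrong: protonolysis of the benzofuran-3-yl palladium bond before the alkene inserts, which ends in plain cycloisomerisation; protonation of the palladium enolate after insertion, which ends in conjugate addition instead of β-hydride elimination; oxidative side reactions of the free, electron-rich phenol ring under air and iodide; oxa-Michael addition of a phenol to the vinyl ketone.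
- Fallback, from 5 back to 7: cycloisomerise 5 with CuI and Et3N in DMF at 80 °C to methyl 3-(6-hydroxy-4-methyl-1-benzofuran-2-yl)propanoate F1. Acetylate with Ac2O in pyridine to methyl 3-(6-acetoxy-4-methyl-1-benzofuran-2-yl)propanoate F2, in which the acetate deactivates ring A. Formylate at C3 under Vilsmeier–Haack conditions (POCl3, DMF) to methyl 3-(6-acetoxy-3-formyl-4-methyl-1-benzofuran-2-yl)propanoate F3. Olefinate by a Horner–Wadsworth–Emmons reaction with diethyl (2-oxobutyl)phosphonate (LiCl, DBU, MeCN) to methyl 3-{6-acetoxy-4-methyl-3-[(E)-3-oxopent-1-en-1-yl]-1-benzofuran-2-yl}propanoate F4. Remove the acetate with K2CO3 in MeOH to return to 7.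

**Step 5 (key step).**
- What may go wrong: slow and reversible conjugate addition of a tertiary carbanion to a β carbon shielded by the C2 chain and the C4 methyl, so that retro-Michael cleavage and self-condensation of the enone through its ethyl-side enolate compete before the Claisen closure can trap the adduct.
- Fallback, from 7 back to 12: after silylation of the phenol in the flask (TMSCl, Et3N), carry out a TiCl4-promoted Mukaiyama–Michael addition of 1-methoxy-1-(trimethylsilyloxy)prop-1-ene in CH2Cl2 at −78 °C. Aqueous work-up should give the δ-keto ester methyl 3-[6-hydroxy-2-(3-methoxy-3-oxopropyl)-4-methyl-1-benzofuran-3-yl]-2-methyl-5-oxoheptanoate F5. Lewis acid activation and a less hindered secondary nucleophile replace the malonate. Claisen cyclisation of F5 with NaOMe in refluxing MeOH closes the same C4'–C5' bond and gives 12 directly, without a decarboxylation.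

**Step 7 (dehydrogenation).**
- What may go wrong: incomplete dehydrogenation, or hydrogen transfer between molecules that leaves reduced ring C material, because the ring must flatten against three flanking ortho substituents and the polar substrate may bind poorly to the catalyst at the temperature available.
- Fallback, from 12 back to 13: silylate with TMSOTf and Et3N in CH2Cl2 to the silyl dienol ether methyl 3-{3-[2,4-dimethyl-3,5-bis(trimethylsilyloxy)cyclohexa-2,4-dien-1-yl]-4-methyl-6-(trimethylsilyloxy)-1-benzofuran-2-yl}propanoate F6. Oxidise with Pd(OAc)2 in MeCN at room temperature (Saegusa–Ito oxidation), then cleave the silyl ethers with dilute HCl in MeOH; the dienone formed tautomerises to 13. The direction of the second enolisation does not matter, since both dienol ethers lead to the same arene.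

**Step 3 (Sonogashira coupling).**
- What may go wrong: premature 5-endo cyclisation of the coupled alkynylphenol under copper and amine, which would leave C3 unsubstituted, and slow oxidative addition into an electron-rich, doubly ortho-substituted iodide that tempts heating.
- Fallback, from 3 back to 5: acetylate 3 (Ac2O, pyridine) to 4-iodo-5-methyl-1,3-phenylene diacetate F7, which is less electron-rich and cannot cyclise. Couple with 4 under the same catalyst to methyl 5-(2,4-diacetoxy-6-methylphenyl)pent-4-ynoate F8. Release 5 with catalytic K2CO3 in MeOH at 0 °C.

**Step 6 (Krapcho dealkoxycarbonylation).**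
- What may go wrong: loss of chemoselectivity between the two methyl esters at 150 °C, or incomplete reaction at the crowded quaternary centre.
- Fallback, from 10 back to 13: cleave both methyl esters on purpose with LiI in refluxing pyridine, then acidify with aq. HCl. Decarboxylation of the β-keto acid should give 3-[3-(2,4-dimethyl-3,5-dioxocyclohexyl)-6-hydroxy-4-methyl-1-benzofuran-2-yl]propanoic acid F9. Dehydrogenate over Pd/C as in step 7 to 3-[3-(3,5-dihydroxy-2,4-dimethylphenyl)-6-hydroxy-4-methyl-1-benzofuran-2-yl]propanoic acid F10. Fischer esterification (MeOH, cat. H2SO4, reflux) gives 13.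

## Further compounds

F1 | step 4 | methyl 3-(6-hydroxy-4-methyl-1-benzofuran-2-yl)propanoate | COC(=O)CCc1cc2c(C)cc(O)cc2o1
F2 | step 4 | methyl 3-(6-acetoxy-4-methyl-1-benzofuran-2-yl)propanoate | COC(=O)CCc1cc2c(C)cc(OC(C)=O)cc2o1
F3 | step 4 | methyl 3-(6-acetoxy-3-formyl-4-methyl-1-benzofuran-2-yl)propanoate | COC(=O)CCc1oc2cc(OC(C)=O)cc(C)c2c1C=O
F4 | step 4 | methyl 3-{6-acetoxy-4-methyl-3-[(E)-3-oxopent-1-en-1-yl]-1-benzofuran-2-yl}propanoate | COC(=O)CCc1oc2cc(OC(C)=O)cc(C)c2c1/C=C/C(=O)CC
F5 | step 5 | methyl 3-[6-hydroxy-2-(3-methoxy-3-oxopropyl)-4-methyl-1-benzofuran-3-yl]-2-methyl-5-oxoheptanoate (racemic mixture of diastereomers) | COC(=O)CCc1oc2cc(O)cc(C)c2c1C(CC(=O)CC)C(C)C(=O)OC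
F6 | step 7 | methyl 3-{3-[2,4-dimethyl-3,5-bis(trimethylsilyloxy)cyclohexa-2,4-dien-1-yl]-4-methyl-6-(trimethylsilyloxy)-1-benzofuran-2-yl}propanoate (racemic) | COC(=O)CCc1oc2cc(O[Si](C)(C)C)cc(C)c2c1C1CC(O[Si](C)(C)C)=C(C)C(O[Si](C)(C)C)=C1C
F7 | step 3 | 4-iodo-5-methyl-1,3-phenylene diacetate | CC(=O)Oc1cc(C)c(I)c(OC(C)=O)c1
F8 | step 3 | methyl 5-(2,4-diacetoxy-6-methylphenyl)pent-4-ynoate | COC(=O)CCC#Cc1c(C)cc(OC(C)=O)cc1OC(C)=O
F9 | step 6 | 3-[3-(2,4-dimethyl-3,5-dioxocyclohexyl)-6-hydroxy-4-methyl-1-benzofuran-2-yl]propanoic acid (racemic mixture of diastereomers) | OC(=O)CCc1oc2cc(O)cc(C)c2c1C1CC(=O)C(C)C(=O)C1C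
F10 | step 6 | 3-[3-(3,5-dihydroxy-2,4-dimethylphenyl)-6-hydroxy-4-methyl-1-benzofuran-2-yl]propanoic acid | OC(=O)CCc1oc2cc(O)cc(C)c2c1-c1cc(O)c(C)c(O)c1C
A1 | alternative 1 | methyl (E)-3-[trans-3-(3,5-dimethoxy-2,4-dimethylphenyl)-6-methoxy-4-methyl-2,3-dihydro-1-benzofuran-2-yl]prop-2-enoate (racemic, one enantiomer drawn) | COC(=O)/C=C/[C@@H]1Oc2cc(OC)cc(C)c2[C@H]1c1cc(OC)c(C)c(OC)c1C
A2 | alternative 1 | 2-[(3,5-dimethoxy-2,4-dimethylphenyl)(4-methylbenzenesulfonyl)methyl]-5-methoxy-3-methylphenol (racemic) | COc1cc(C)c(C(c2cc(OC)c(C)c(OC)c2C)S(=O)(=O)c2ccc(C)cc2)c(O)c1
A3 | alternative 1 | [(E)-4-methoxy-4-oxobut-2-en-1-yl]dimethylsulfonium bromide | COC(=O)/C=C/C[S+](C)C.[Br-]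
A4 | alternative 1 | methyl 3-[3-(3,5-dimethoxy-2,4-dimethylphenyl)-6-methoxy-4-methyl-1-benzofuran-2-yl]propanoate | COC(=O)CCc1oc2cc(OC)cc(C)c2c1-c1cc(OC)c(C)c(OC)c1C
A5 | alternative 2 | methyl 4-(2-bromo-3-methoxy-5-methylphenoxy)-5-(3,5-dimethoxy-2,4-dimethylphenyl)-5-oxopentanoate (racemic) | COC(=O)CCC(Oc1cc(C)cc(OC)c1Br)C(=O)c1cc(OC)c(C)c(OC)c1C
A6 | alternative 2 | methyl 3-[7-bromo-3-(3,5-dimethoxy-2,4-dimethylphenyl)-6-methoxy-4-methyl-1-benzofuran-2-yl]propanoate | COC(=O)CCc1oc2c(Br)c(OC)cc(C)c2c1-c1cc(OC)c(C)c(OC)c1C
A7 | alternative 3 | 2-[4-(3,5-dimethoxy-2,4-dimethylphenyl)-5-(3-methoxy-3-oxopropyl)-3-(prop-1-en-2-yl)furan-2-yl]acetic acid | COC(=O)CCc1oc(CC(=O)O)c(C(C)=C)c1-c1cc(OC)c(C)c(OC)c1C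
A8 | alternative 3 | methyl 3-[6-acetoxy-3-(3,5-dimethoxy-2,4-dimethylphenyl)-4-methyl-1-benzofuran-2-yl]propanoate | COC(=O)CCc1oc2cc(OC(C)=O)cc(C)c2c1-c1cc(OC)c(C)c(OC)c1C
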